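The route rests on disconnecting the quaternary C9–C10 bond and the C5–C6 bond across one ring-A enone: in the target, C10 and C5 are the β- and α-carbons of a C4 carbonyl (the later tertiary carbinol). One copper-catalysed enantioselective conjugate addition of an (E)-alkenylalane carrying C9, C8, C7 and the silyl-protected C11 carbinol, with capture of the aluminium enolate by formaldehyde (C6), therefore assembles the whole bicyclic carbon framework bar the C15 methyl and sets C10 and C5. Its precursors are 3-methylcyclohex-2-enone, monomeric formaldehyde and the alane from hydroalumination of silylated 2-methylpent-4-yn-2-ol. Ring B is closed afterwards by aldol condensation (C6=C7); the C3/C4 diol comes from osmylation of a C3=C4 methyl alkene.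

Key step: step 2

Numbering used throughout (eudesmane type): ring A is C1–C5 plus C10, ring B is C5–C10. C3 bears the ester, C4 the tertiary OH and methyl C15, C10 the methyl C14, C7 the carbinol C11. β is the face of C14, α the opposite face. Primed numbers belong to the acyl group.

Remark on C5: methyl and alkenyl on C10 are too similar in size for base equilibration next to the C4 ketone to bias C5 in the monocycle. C5 is therefore taken from the kinetic capture in step 2, and the minor epimer is to be removed by chromatography at compound 8.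

Remark on order: the C4 ketone is converted into the C3/C4 diol before ring B is closed, so that C5 never becomes the acidic centre of an ene-dione.

Assumption: the antipode of the imidazolinium ligand that gives R at C10 is picked in a trial run; both antipodes are accessible.

Step 1
Reactants: 1 2-methylpent-4-yn-2-ol
Product: 2 triethyl[(2-methylpent-4-yn-2-yl)oxy]silane
Conditions: Et3SiOTf, 2,6-lutidine, CH2Cl2, 0 °C
Reagents that add atoms: triethylsilyl trifluoromethanesulfonate, CC[Si](CC)(CC)OS(=O)(=O)C(F)(F)F
Why: A silyl triflate with a hindered pyridine base silylates the tertiary alcohol (O-silylation) and leaves the terminal alkyne free for hydroalumination.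

Step 2
Reactants: 2 triethyl[(2-methylpent-4-yn-2-yl)oxy]silane; 3 3-methylcyclohex-2-en-1-one; 4 formaldehyde (monomer, cracked from dry paraformaldehyde)
Product: 7 (2S,3R)-2-(hydroxymethyl)-3-methyl-3-[(1E)-4-methyl-4-(triethylsilyloxy)pent-1-en-1-yl]cyclohexan-1-one, via (E)-alkenyl(diisobutyl)alane 5 (not isolated), via diisobutylaluminium enolate 6 (not isolated)
Conditions: i-Bu2AlH, hexanes, 55 °C; then 3, Cu(OTf)2 (5 mol%), chiral sulfonate-bearing imidazolinium salt (5 mol%), THF, −50 → −15 °C; then CH2O (g), −78 °C; aq. potassium sodium tartrate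
Reagents that add atoms: none
Why: syn-Hydroalumination of the alkyne gives the (E)-alkenylalane 5, whose alkenyl group passes to copper bound to the N-heterocyclic carbene (freed from the imidazolinium salt by the alane) and adds to C10 of the enone through a copper–alkene complex, the sulfonate bridging to aluminium; the aluminium enolate 6 then attacks formaldehyde at C5 in an aldol addition. The closest known reaction type is the carbene–copper-catalysed enantioselective conjugate addition of alkenylaluminium reagents to β-methylcyclohexenone, combined with aldehyde capture of the aluminium enolate. No ring is closed. C10 is set by the catalyst, and C5 by the substrate, formaldehyde entering axially on the enolate face away from the larger alkenyl group so that C6 should lie trans to C9. The step needs 1,4- over 1,2-addition and alkenyl over isobutyl transfer, secured by copper catalysis and the faster transfer of the sp2 carbon, and carbon capture over proton quench, secured by dry monomeric formaldehyde at −78 °C.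

Step 3
Reactants: 7 (2S,3R)-2-(hydroxymethyl)-3-methyl-3-[(1E)-4-methyl-4-(triethylsilyloxy)pent-1-en-1-yl]cyclohexan-1-one
Product: 8 (2S,3R)-3-methyl-3-[(1E)-4-methyl-4-(triethylsilyloxy)pent-1-en-1-yl]-2-[(triethylsilyloxy)methyl]cyclohexan-1-one
Conditions: Et3SiCl, imidazole, CH2Cl2, 0 °C
Reagents that add atoms: chlorotriethylsilane, CC[Si](Cl)(CC)CC
Why: Imidazole-promoted silylation of the primary alcohol masks the retro-aldol-prone β-hydroxy ketone under near-neutral conditions without touching C5.

Step 4
Reactants: 8 (2S,3R)-3-methyl-3-[(1E)-4-methyl-4-(triethylsilyloxy)pent-1-en-1-yl]-2-[(triethylsilyloxy)methyl]cyclohexan-1-one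
Product: 10 5-methyl-5-[(1E)-4-methyl-4-(triethylsilyloxy)pent-1-en-1-yl]-6-[(triethylsilyloxy)methyl]cyclohex-1-en-1-yl trifluoromethanesulfonate (C3=C4 enol triflate; C5 and C10 as in 8), via potassium C3-enolate 9 (not isolated)
Conditions: KN(SiMe3)2, THF, −78 °C; PhNTf2, −78 → 0 °C; aq. NH4Cl
Reagents that add atoms: N-phenylbis(trifluoromethanesulfonimide), O=S(=O)(N(c1ccccc1)S(=O)(=O)C(F)(F)F)C(F)(F)F
Why: The bulky amide removes the less hindered C3 proton under kinetic control (C5 is tertiary and next to the quaternary C10), and O-triflation of the enolate fixes the C3=C4 double bond (enol triflate formation).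

Step 5
Reactants: 10 the C3=C4 enol triflate
Product: 12 5-[2-hydroxy-4-methyl-4-(triethylsilyloxy)pentyl]-5-methyl-6-[(triethylsilyloxy)methyl]cyclohex-1-en-1-yl trifluoromethanesulfonate (C8 epimers), via C8 9-borabicyclononyl borane 11 (not isolated)
Conditions: 9-BBN dimer, THF, 65 °C; then NaBO3·4H2O, THF/H2O, rt
Reagents that add atoms: sodium perborate, [Na+].[Na+].O[B-]1(O)OO[B-](O)(O)OO1
Why: Hydroboration–oxidation: 9-BBN adds to the only electron-rich alkene with boron at C8, the carbon remote from the quaternary C10, while the electron-poor enol triflate is inert; perborate oxidises the C–B bond without cleaving the triflate, and the C8 configuration is irrelevant because C8 becomes a ketone.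

Step 6
Reactants: 12 the C8 alcohol enol triflate
Product: 13 1-{1,3-dimethyl-2-[(triethylsilyloxy)methyl]cyclohex-3-en-1-yl}-4-methyl-4-(triethylsilyloxy)pentan-2-ol (C3=C4 alkene bearing C15; C5 and C10 as in 8; C8 epimers)
Conditions: MeMgBr (3.5 equiv), Fe(acac)3 (10 mol%), THF/NMP, −20 → 0 °C
Reagents that add atoms: methylmagnesium bromide, C[Mg]Br
Why: Iron-catalysed Kumada-type cross-coupling replaces the triflate by methyl (C15) without moving the double bond, the first equivalent of Grignard reagent only deprotonating the C8 hydroxyl.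

Step 7
Reactants: 13 the C3=C4 methyl alkene
Product: 14 5-[2-hydroxy-4-methyl-4-(triethylsilyloxy)pentyl]-1,5-dimethyl-6-[(triethylsilyloxy)methyl]cyclohexane-1,2-diol (3α,4α-diol, 4β-methyl, 5β-CH2OSiEt3, 10β-methyl; C8 epimers)
Conditions: K2OsO2(OH)4 (5 mol%), NMO, acetone/H2O, rt
Reagents that add atoms: N-methylmorpholine N-oxide, C[N+]1([O-])CCOCC1; water, O
Why: Catalytic osmylation is a syn addition to the only alkene left, and the reagent should approach anti to the allylic C5 CH2OSi group, as is usual for 2,6,6-trisubstituted cyclohex-2-enes, which places both new oxygens α and the C15 methyl β.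

Step 8
Reactants: 14 the 3α,4α-diol
Product: 15 3α,4α-O-isopropylidene acetal of 14 (C8 hydroxyl free; C8 epimers)
Conditions: Me2C(OMe)2, PPTS (cat.), acetone, rt
Reagents that add atoms: 2,2-dimethoxypropane, COC(C)(C)OC
Why: Acid-catalysed transketalisation converts only the cis-1,2-diol into the five-membered acetonide, which guards C3–OH against oxidation and C4–OH against retro-aldol cleavage once C6 is an aldehyde.

Step 9
Reactants: 15 the acetonide
Product: 16 ring-A keto aldehyde: C6 formyl group on C5 and 4-methyl-2-oxo-4-(triethylsilyloxy)pentyl chain on C10 (3α,4α-acetonide kept; C5 and C10 unchanged)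
Conditions: (COCl)2, DMSO, CH2Cl2, −78 → −30 °C; Et3N, −78 → 0 °C
Reagents that add atoms: none
Why: Swern oxidation turns the C8 alcohol into the ketone and, with excess activated DMSO, converts the primary triethylsilyl ether directly into the C6 aldehyde, whereas the hindered tertiary silyl ether and the acetonide persist and the cold amine quench spares C5.

Step 10
Reactants: 16 the keto aldehyde
Product: 17 (3R,4S,5R,10R)-3,4-(isopropylidenedioxy)-11-(triethylsilyloxy)eudesm-6-en-8-one
Conditions: piperidine, AcOH, toluene, 60 °C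
Reagents that add atoms: none
Why: Intramolecular Mannich-type aldol condensation: the C7 enol of the ketone attacks the C6 iminium in a 6-(enolendo)-exo-trig closure (attack from C9 would give a cyclobutane), and loss of piperidine from C6 rather than silanolate from C11 gives the C6=C7 enone; C5 should hold because its enamine would be an exocyclic double bond between two quaternary carbons.

Step 11
Reactants: 17 the protected bicyclic enone
Product: 18 (3R,4S,5R,10R)-3,4,11-trihydroxyeudesm-6-en-8-one
Conditions: TsOH·H2O (cat.), MeOH, rt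
Reagents that add atoms: none
Why: Acid-catalysed methanolysis (transketalisation and desilylation) removes the acetonide and the tertiary silyl ether together under conditions too mild to ionise the tertiary alcohols or shift the enone.

Step 12
Reactants: 19 tiglic acid
Product: 20 (E)-2-methylbut-2-en-1-ol
Conditions: LiAlH4, Et2O, 0 °C → rt
Reagents that add atoms: none
Why: Hydride reduction of the conjugated acid at the carbonyl (1,2-reduction) gives the allylic alcohol with the E geometry intact.

Step 13
Reactants: 20 (E)-2-methylbut-2-en-1-ol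
Product: 21 [(2R,3R)-2,3-dimethyloxiran-2-yl]methanol
Conditions: Ti(OiPr)4 (10 mol%), D-(−)-diisopropyl tartrate (12 mol%), t-BuOOH, 4 Å MS, CH2Cl2, −20 °C
Reagents that add atoms: tert-butyl hydroperoxide, CC(C)(C)OO
Why: Sharpless asymmetric epoxidation: the titanium tartrate complex delivers oxygen to one face of the allylic alcohol, the D-(−)-tartrate giving the (2R,3R)-epoxide in which the two methyl groups stay cis.

Step 14
Reactants: 21 [(2R,3R)-2,3-dimethyloxiran-2-yl]methanol
Product: 22 (2S,3R)-2,3-dimethyloxirane-2-carboxylic acid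
Conditions: RuCl3·xH2O (cat.), NaIO4, MeCN/EtOAc/H2O, 0 °C → rt
Reagents that add atoms: water, O
Why: RuO4 generated in situ oxidises the primary alcohol through the aldehyde hydrate to the acid without opening the epoxide; the change of the C2 descriptor from R to S is only a change of CIP priorities.

Step 15
Reactants: 18 (3R,4S,5R,10R)-3,4,11-trihydroxyeudesm-6-en-8-one; 22 (2S,3R)-2,3-dimethyloxirane-2-carboxylic acid
Product: 24 (3R,4S,5R,10R)-4,11-dihydroxy-8-oxoeudesm-6-en-3-yl (2S,3R)-2,3-dimethyloxirane-2-carboxylate, via mixed trichlorobenzoic anhydride 23 (not isolated)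
Conditions: 22, 2,4,6-Cl3C6H2COCl, Et3N, THF, rt; then 18, DMAP, toluene, rt → 40 °C
Reagents that add atoms: none
Why: Yamaguchi esterification: the mixed anhydride acylates DMAP and then the only secondary hydroxyl, the axial C3–OH, while the two tertiary alcohols are too hindered to react.

Step 16
Reactants: 24 the epoxy ester
Product: 25 (3R,4S,5R,10R)-4,11-dihydroxy-8-oxoeudesm-6-en-3-yl (2R,3S)-3-chloro-2-hydroxy-2-methylbutanoate (CNP0288516.1)
Conditions: HCl (4 M in dioxane, 1.5 equiv), CH2Cl2, −20 → 0 °C
Reagents that add atoms: hydrogen chloride, Cl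
Why: Acid-promoted epoxide opening: chloride attacks the protonated epoxide at the secondary C3′ in an SN2 manner with inversion (the quaternary C2′ next to the carbonyl is hindered and deactivated), which gives the (2R,3S)-chlorohydrin ester.

Compound list
1 | 2-methylpent-4-yn-2-ol | CC(C)(O)CC#C | starting material
2 | triethyl[(2-methylpent-4-yn-2-yl)oxy]silane | CC(C)(CC#C)O[Si](CC)(CC)CC | intermediate
3 | 3-methylcyclohex-2-en-1-one | CC1=CC(=O)CCC1 | starting material
4 | formaldehyde (monomer from paraformaldehyde) | C=O | starting material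
5 | (E)-diisobutyl[4-methyl-4-(triethylsilyloxy)pent-1-en-1-yl]alane | CC(C)C[Al](CC(C)C)/C=C/CC(C)(C)O[Si](CC)(CC)CC | intermediate (not isolated)
6 | diisobutylaluminium C4=C5 enolate of the conjugate adduct (C10 as in 7) | CC(C)C[Al](CC(C)C)OC1=C[C@@](C)(/C=C/CC(C)(C)O[Si](CC)(CC)CC)CCC1 | intermediate (not isolated)
7 | (2S,3R)-2-(hydroxymethyl)-3-methyl-3-[(1E)-4-methyl-4-(triethylsilyloxy)pent-1-en-1-yl]cyclohexan-1-one | O=C1CCC[C@](C)(/C=C/CC(C)(C)O[Si](CC)(CC)CC)[C@H]1CO | intermediate
8 | (2S,3R)-3-methyl-3-[(1E)-4-methyl-4-(triethylsilyloxy)pent-1-en-1-yl]-2-[(triethylsilyloxy)methyl]cyclohexan-1-one | O=C1CCC[C@](C)(/C=C/CC(C)(C)O[Si](CC)(CC)CC)[C@H]1CO[Si](CC)(CC)CC | intermediate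
9 | potassium C3=C4 enolate of 8 | [K+].[O-]C1=CCC[C@](C)(/C=C/CC(C)(C)O[Si](CC)(CC)CC)[C@H]1CO[Si](CC)(CC)CC | intermediate (not isolated)
10 | 5-methyl-5-[(1E)-4-methyl-4-(triethylsilyloxy)pent-1-en-1-yl]-6-[(triethylsilyloxy)methyl]cyclohex-1-en-1-yl trifluoromethanesulfonate | O=S(=O)(OC1=CCC[C@](C)(/C=C/CC(C)(C)O[Si](CC)(CC)CC)[C@H]1CO[Si](CC)(CC)CC)C(F)(F)F | intermediate
11 | C8 9-borabicyclo[3.3.1]nonan-9-yl adduct of 10 (C8 epimers) | O=S(=O)(OC1=CCC[C@](C)(CC(CC(C)(C)O[Si](CC)(CC)CC)B2C3CCCC2CCC3)[C@H]1CO[Si](CC)(CC)CC)C(F)(F)F | intermediate (not isolated)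
12 | 5-[2-hydroxy-4-methyl-4-(triethylsilyloxy)pentyl]-5-methyl-6-[(triethylsilyloxy)methyl]cyclohex-1-en-1-yl trifluoromethanesulfonate (C8 epimers) | O=S(=O)(OC1=CCC[C@](C)(CC(O)CC(C)(C)O[Si](CC)(CC)CC)[C@H]1CO[Si](CC)(CC)CC)C(F)(F)F | intermediate
13 | 1-{1,3-dimethyl-2-[(triethylsilyloxy)methyl]cyclohex-3-en-1-yl}-4-methyl-4-(triethylsilyloxy)pentan-2-ol (C8 epimers) | CC1=CCC[C@](C)(CC(O)CC(C)(C)O[Si](CC)(CC)CC)[C@H]1CO[Si](CC)(CC)CC | intermediate
14 | 5-[2-hydroxy-4-methyl-4-(triethylsilyloxy)pentyl]-1,5-dimethyl-6-[(triethylsilyloxy)methyl]cyclohexane-1,2-diol (3α,4α-diol; C8 epimers) | O[C@@H]1CC[C@](C)(CC(O)CC(C)(C)O[Si](CC)(CC)CC)[C@@H](CO[Si](CC)(CC)CC)[C@]1(C)O | intermediate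
15 | 3α,4α-O-isopropylidene acetal of 14 (C8 epimers) | CC1(C)O[C@@H]2CC[C@](C)(CC(O)CC(C)(C)O[Si](CC)(CC)CC)[C@@H](CO[Si](CC)(CC)CC)[C@]2(C)O1 | intermediate
16 | ring-A keto aldehyde (C6 formyl on C5; 4-methyl-2-oxo-4-(triethylsilyloxy)pentyl on C10; 3α,4α-acetonide) | CC1(C)O[C@@H]2CC[C@](C)(CC(=O)CC(C)(C)O[Si](CC)(CC)CC)[C@@H](C=O)[C@]2(C)O1 | intermediate
17 | (3R,4S,5R,10R)-3,4-(isopropylidenedioxy)-11-(triethylsilyloxy)eudesm-6-en-8-one | CC1(C)O[C@@H]2CC[C@]3(C)CC(=O)C(C(C)(C)O[Si](CC)(CC)CC)=C[C@H]3[C@]2(C)O1 | intermediate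
18 | (3R,4S,5R,10R)-3,4,11-trihydroxyeudesm-6-en-8-one | O[C@@H]1CC[C@]2(C)CC(=O)C(C(C)(C)O)=C[C@H]2[C@]1(C)O | intermediate
19 | tiglic acid, (E)-2-methylbut-2-enoic acid | C/C=C(C)/C(=O)O | starting material
20 | (E)-2-methylbut-2-en-1-ol | C/C=C(C)/CO | intermediate
21 | [(2R,3R)-2,3-dimethyloxiran-2-yl]methanol | C[C@H]1O[C@]1(C)CO | intermediate
22 | (2S,3R)-2,3-dimethyloxirane-2-carboxylic acid | C[C@H]1O[C@]1(C)C(=O)O | intermediate
23 | (2S,3R)-2,3-dimethyloxirane-2-carboxylic 2,4,6-trichlorobenzoic anhydride | C[C@H]1O[C@]1(C)C(=O)OC(=O)c1c(Cl)cc(Cl)cc1Cl | intermediate (not isolated)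
24 | (3R,4S,5R,10R)-4,11-dihydroxy-8-oxoeudesm-6-en-3-yl (2S,3R)-2,3-dimethyloxirane-2-carboxylate | C[C@H]1O[C@]1(C)C(=O)O[C@@H]1CC[C@]2(C)CC(=O)C(C(C)(C)O)=C[C@H]2[C@]1(C)O | intermediate
25 | (3R,4S,5R,10R)-4,11-dihydroxy-8-oxoeudesm-6-en-3-yl (2R,3S)-3-chloro-2-hydroxy-2-methylbutanoate | C[C@H](Cl)[C@](C)(O)C(=O)O[C@@H]1CC[C@]2(C)CC(=O)C(C(C)(C)O)=C[C@H]2[C@]1(C)O | target

Total step count: 16. Longest linear sequence: 13 (steps 1–11, 15, 16); the acid branch is steps 12–14.

Steps most likely to fail

Step 2. The aluminium enolate may be protonated instead of hydroxymethylated, formaldehyde may polymerise before it is captured, and the facial discrimination at C5 may be weak. The fallback sets out from the aluminium enolate 6 (made from 2 and 3 as in step 2) and separates the two bond formations in time. The enolate is silylated in the flask with Et3SiOTf to the triethylsilyl enol ether F1, which is isolated. F1 is then hydroxymethylated at C5 in a Mukaiyama aldol reaction with aqueous formaldehyde and Yb(OTf)3 in THF/H2O, which returns to the route at 7.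

Step 10. The C11 silyloxy group may be lost by β-elimination from the ketone enol, iminium formation at the hindered aldehyde may be slow, or C5 may epimerise before closure. The fallback sets out from 16 and splits addition from elimination. K2CO3 in MeOH at 0 °C should stop at the aldol adduct, the C6 β-hydroxy ketone F5. Its secondary hydroxyl is converted with MsCl and Et3N in CH2Cl2 into the C6 mesylate F6. DBU then eliminates methanesulfonate across C6–C7, a far better leaving group than the C11 silanolate, and the route is rejoined at 17.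

Step 7. Osmylation of the conformationally mobile monocycle may show poor facial selectivity. The fallback sets out from 13 and moves the dihydroxylation behind ring closure. Swern oxidation as in step 9 gives the keto aldehyde F2, which still holds the C3=C4 alkene. Piperidinium acetate closes ring B to the dienone F3. Osmylation (K2OsO2(OH)4, NMO) of this rigid trans-fused bicycle gives the 3α,4α-diol F4; the axial C14 methyl blocks the β-face and the enone double bond is too electron-poor to react. TsOH in MeOH removes the C11 silyl group and returns to the route at 18. This order is two steps shorter but is not the first choice, because the β,γ-unsaturated aldehyde F2 is more prone to double-bond migration and epimerisation at C5.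

Further compounds
F1 | step 2 | triethylsilyl enol ether (C4=C5) of the conjugate adduct | CC[Si](CC)(CC)OC1=C[C@@](C)(/C=C/CC(C)(C)O[Si](CC)(CC)CC)CCC1
F2 | step 7 | keto aldehyde with C3=C4 methyl alkene (C6 formyl on C5; 4-methyl-2-oxo-4-(triethylsilyloxy)pentyl on C10) | CC1=CCC[C@](C)(CC(=O)CC(C)(C)O[Si](CC)(CC)CC)[C@H]1C=O
F3 | step 7 | (5R,10R)-11-(triethylsilyloxy)eudesma-3,6-dien-8-one | CC1=CCC[C@]2(C)CC(=O)C(C(C)(C)O[Si](CC)(CC)CC)=C[C@@H]12
F4 | step 7 | (3R,4S,5R,10R)-3,4-dihydroxy-11-(triethylsilyloxy)eudesm-6-en-8-one | O[C@@H]1CC[C@]2(C)CC(=O)C(C(C)(C)O[Si](CC)(CC)CC)=C[C@H]2[C@]1(C)O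
F5 | step 10 | 6-hydroxy-3,4-(isopropylidenedioxy)-11-(triethylsilyloxy)eudesman-8-one (aldol adduct; C6 and C7 epimers) | CC1(C)O[C@@H]2CC[C@]3(C)CC(=O)C(C(C)(C)O[Si](CC)(CC)CC)C(O)[C@H]3[C@]2(C)O1
F6 | step 10 | C6 methanesulfonate of F5 | CC1(C)O[C@@H]2CC[C@]3(C)CC(=O)C(C(C)(C)O[Si](CC)(CC)CC)C(OS(C)(=O)=O)[C@H]3[C@]2(C)O1
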